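The data come from a simulation for an exercise.

| flask | starting material | coupling partner | free catalyst | time |
|---|---|---|---|---|
| Monday's | 0.300 M | 0.360 M | 0.00600 M |  |
| Wednesday's | 0.180 M | 0.240 M | 0.00600 M |  |
| Tuesday's | 0.300 M | 0.720 M | 0.00600 M |  |
| Sunday's | 0.900 M | 0.360 M | 0.00600 M |  |
| Saturday's | 0.0990 M | 0.120 M | 0.00600 M | 97 min |

| run | time / min | [starting material] / M |
|---|---|---|
| Monday's run | 3.5 | 0.241 |
| Monday's run | 11 | 0.216 |
| Monday's run | 20 | 0.206 |
| Monday's run | 32 | 0.208 |
| Monday's run | 46 | 0.199 |
| Monday's run | 61 | 0.198 |
| Monday's run | 78 | 0.190 |
| Monday's run | 97 | 0.200 |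
| Wednesday's run | 3.5 | 0.142 |
| Wednesday's run | 11 | 0.122 |
| Wednesday's run | 20 | 0.116 |
| Wednesday's run | 32 | 0.110 |
| Wednesday's run | 46 | 0.114 |
| Wednesday's run | 61 | 0.113 |
| Wednesday's run | 78 | 0.107 |
| Wednesday's run | 97 | 0.107 |
| Tuesday's run | 3.5 | 0.250 |
| Tuesday's run | 11 | 0.233 |
| Tuesday's run | 20 | 0.233 |
| Tuesday's run | 32 | 0.233 |
| Tuesday's run | 46 | 0.227 |
| Tuesday's run | 61 | 0.229 |
| Tuesday's run | 78 | 0.225 |
| Tuesday's run | 97 | 0.231 |
| Sunday's run | 3.5 | 0.769 |
| Sunday's run | 11 | 0.726 |
| Sunday's run | 20 | 0.713 |
| Sunday's run | 32 | 0.709 |
| Sunday's run | 46 | 0.711 |
| Sunday's run | 61 | 0.701 |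
| Sunday's run | 78 | 0.705 |
| Sunday's run | 97 | 0.710 |

(each reading ± 0.004 M)

- Overall: starting material + coupling partner -> target, with free catalyst as catalyst.
- Constant volume, constant temperature.
- What is held in complexes is read along with the free species.
- "The second partner" is coupling partner.
- An order is taken over about fifteen percent of the charge, up and down.

- apparent order in [starting material] of the starting rate, round the charge of the Monday's run (the rate where two percent of its starting material have turned into target) (one fixed amount of target, the same in the runs compared)
- apparent order in [coupling partner] of the starting rate, round the charge of the Monday's run (the rate where two percent of its starting material have turned into target)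
- starting material in the Saturday's run at 97 min, as a share of the starting material charged

1. Amounts first. In Monday's run the share of the charge turned levels off, over the last 4 readings, at 34.4%; in Wednesday's run it levels off at 38.7%. At the first reading these runs already stand at 19.7% and 21.1%.

2. I describe such a curve by two times. The stall time is the time in which the gap to the plateau shrinks by a factor e, read from the gap left at the first reading. The fill time is the stall time divided by the plateau share: how long the whole charge would take at the rate my curve starts with. So plateau share = stall time / fill time.

3. Monday's run gives a stall time of 4.13 min and a fill time of 12.0 min. Wednesday's run, more dilute in both reactants, gives a stall time of 4.45 min and a fill time of 11.5 min. These are readings with scatter, but dilution moved the fill time little.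

4. Saturday's run dilutes Wednesday's again. Round one keeps Wednesday's stall time and fill time, which leaves 61.3% of the starting material. Round two lets the stall time change: from Monday's run to Wednesday's it grew by a factor 1.08 while the coupling partner fell by a factor 1.50, and the starting material fell as well. The same power over the factor 2.00 from Wednesday's coupling partner to Saturday's gives a stall time of 5.05 min for Saturday's run. I commit to 56.0% left.

5. The forecast says 59% left (50% to 68%), with orders of 0.7 and −0.15, reasoning that “the catalyst dies or is shut down”. My share left is lower than the forecast's.

6. The flask gives orders of 0.86 and 0.39, and 53.6% left in Saturday's run.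

    free catalyst + starting material ⇌ catalyst-substrate complex (42.24 M⁻¹ min⁻¹, 9.540 min⁻¹)
    catalyst-substrate complex + coupling partner → target + free catalyst (76.80 M⁻¹ min⁻¹)
    free catalyst + coupling partner → spent catalyst + coupling partner (2.106 M⁻¹ min⁻¹)
    2 coupling partner → lost reagent (0.5898 M⁻¹ min⁻¹)

In Saturday's run 46.4% of the charge turned, which at the fill time of 11.5 min means a stall time of 5.34 min. The same run, with the passing of free catalyst and coupling partner into spent catalyst taken away, leaves 30.9%. At the same fill time that means a stall time of 7.95 min. This catalyst deactivation costs Saturday's run 23 percentage points of its charge.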